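Do not read the nucleophile in elm as an excess: each turnover may cost more of it than the first equation shows.

| flask | electrophile | nucleophile | remark | time |
|---|---|---|---|---|
| dawn | 13 mM | 1.5 equiv | run made earlier |  |
| elm | 19 mM | 1.50 equiv |  | 4.0 d |
| birch | 19 mM | 3.00 equiv |  | 4.0 d |

dawn run (percent of the electrophile charged)

| time / h | electrophile / % | product / % |
|---|---|---|
| 2.50 | 98.5 | 5.0 |
| 4.00 | 94.5 | 4.3 |
| 6.00 | 91.3 | 8.0 |
| 10.0 | 85.6 | 13.1 |
| 15.0 | 80.4 | 17.1 |
| 20.0 | 77.8 | 20.4 |
| 30.0 | 71.2 | 30.8 |

(readings scatter by 1 percentage point)

- amounts and yields of acid set free count idle adduct too
- the earlier runs were read with a standard deviation of 1 percentage point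
- candidate steps: electrophile + nucleophile -> acid set free + product; nucleophile + acid set free <-> protonated nucleophile; nucleophile + acid set free <-> idle adduct

- part of the electrophile that has reacted at the end, elm
- part of the electrophile that has reacted at the end, birch
- what raising the equivalents of nucleophile from its lowest to its highest value here does to the part of the electrophile that has reacted (changes below 5 percentage points count as none) (it falls / it rises / no change)

We hand over two flasks, elm and birch. In each, electrophile and nucleophile make product and set free one acid. That acid can take up a further nucleophile, as protonated nucleophile or idle adduct. So we write the nucleophile balance at two lost per electrophile reacted. Half the equivalents then gives the stall point, the part of the electrophile reacted at which this balance leaves no nucleophile: 75.0 % for elm. By this balance the nucleophile is the limiting reagent in elm. Birch has a stall point of 150 %, above the whole charge of electrophile. Dawn, at the equivalents of elm, had 28.8 % reacted by 30.0 h.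

When you come at 4.0 d, the forecast expects 61 % in elm (52 % to 72 %) and 90 % in birch (80 % to 97 %), so it rises. Its ground is that “each turnover also removes a second nucleophile”. Leave the nucleophile charges alone: the stall point moves in step with them.

The part reacted is 60.9 % in elm and 90.5 % in birch, so it rises, by 30 percentage points, and both lie inside the forecast's ranges.

    electrophile + nucleophile → acid set free + product (k = 0.0130 M⁻¹ min⁻¹)
    nucleophile + acid set free ⇌ protonated nucleophile, settled at all times (K = 3700 M⁻¹)
    nucleophile + acid set free ⇌ idle adduct, settled at all times (K = 53.0 M⁻¹)

At 4.00 d elm stands short of its stall point. The balance leaves 18.8 % of the charged nucleophile in elm, and the flask holds 21 %. The stall point is a mark, not a stop: by 40.0 d elm stands at 85.3 %, past it, with 4.59 mM of acid set free. The neighbour flask is elm with 0.600 equiv of nucleophile. Its stall point is 30.0 %, and it reaches 28.1 % in 4.00 d. The balance leaves 6.48 % of the nucleophile in the neighbour flask, and the flask holds 13 %. Of the electrophile in the neighbour flask, 72 % stands unreacted at that time.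

All runs were computed from invented constants.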